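(The runs were generated by integration for an exercise; scatter was added.)

We start from the charge.

| flask | starting material | remark | time |
|---|---|---|---|
| south-west | 0.67 M | run made earlier |  |
| south | 1.5 M | run made earlier |  |
| flask | 1.0 M |  | 15 d |

- south-west (time / d: target / %, starting material / %): 1.25: 56, 7; 3.00: 55, 6; 8.00: 51, 8; 20.0: 33, 6
- south (time / d: target / %, starting material / %): 1.25: 64, 3; 3.00: 68, 4; 8.00: 71, 6; 20.0: 65, 2

(scatter of a reading: 1.5 percentage points)

- in percentages every species weighs as the starting material in it: one idle adduct or side product counts as two
- for target the idle adduct and crystals are counted in
- as a solid, counted per litre of solution: crystals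
- steps that have been proposed: crystals <-> target; starting material + target -> side product; starting material <-> isomer of the product; starting material <-> target; starting material + target <-> idle adduct
- in an amount of target, one idle adduct counts as one target

1. the moment within 15 d at which there is most target
2. the amount of target, in percent of the starting material charged, at that time

In the south-west run target reads highest at 56% after 1.25 d, and in the south run at 71% after 8.00 d, so the larger charge reaches the larger share. The starting material suggests a reading of this: averaged over its readings it stands at 0.0452 M in the south-west run and 0.0562 M in the south run, although the charges are 0.67 M and 1.5 M, and a concentration that stays put costs a share that falls as the charge rises. We therefore suppose that the top of target lies below a common share by a fixed concentration divided by the charge, and from the two tops we get this withheld concentration, 0.182 M, a value that carries their scatter, since two readings always fit a line.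

For the flask at 1.0 M our own reckoning then gives 64.9%, at a time between 1.25 d and 8.00 d. The forecast, which sees “crystals forming, pulling the equilibrium toward target” in the south run, says 61% (57% to 67%) at 3.5 d (1.5 d to 9 d), which is lower than our figure.

The flask gives 63.7% at 4.66 d.

    crystals ⇌ target, rate k1*(cs1 - [target]) while solid is left; crystals form when [target] > cs1 (solubility = 22.0 mM, k = 3.30 h⁻¹)
    starting material + target → side product (k = 0.200 M⁻¹ h⁻¹)
    starting material ⇌ isomer of the product (K = 5.20, k = 0.160 h⁻¹)
    starting material ⇌ target (K = 0.520, k = 0.310 h⁻¹)
    starting material + target ⇌ idle adduct, settled at all times (K = 5.80 M⁻¹)

At 4.66 d the flask holds 63.7% of target, of which 60.9% are crystals, the resting state of target here, and our 64.9% stands 1.2 percentage points above the 63.7% it gives. We use the same 0.182 M on a neighbour, like the flask but charged with 2.5 M of starting material, a larger charge than either earlier run had: the line gives 75.9%, and that neighbour tops at 79.2%.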